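**Strategy.** The benzotropolone is read as an acid-opened 8-oxabicyclo[3.2.1]octadienone. Its seven-membered ring (T1 C–O beside the ring fusion, T2 C–O, T3 CH, T4 C bearing the gallated flavan, T5 CH) lets T2–T3 and T4–T5 arise from one dipole–alkyne cycloaddition. A rhodium carbenoid from an ortho-formyl aryl diazoketone, already carrying the non-gallated cis-flavan, closes onto the aldehyde oxygen; the resulting benzopyrylium olate adds across an ynone that brings the gallate-bearing C3 and the open chain of the second flavan. One operation thus joins both halves and builds the bridged seven-membered carbocycle; bridge opening, reductive pyran closure and hydrogenolysis follow.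

Key step: step 19

Remark on the chemistry: the benzotropolone is written in one of its two equivalent hydroxy-ketone tautomeric forms. Both flavan units are 2,3-cis (2R,3R), so methyl (R)-glycidate supplies C3 of each. The two bridgehead carbons of the cycloadduct form on both faces and are left unassigned, because step 20 makes them sp2.

Design remark: the catechol beside the diazoketone is held as a diphenylmethylene acetal (no benzyl group able to migrate in an oxonium ylide, no benzylic C–H within reach of the carbenoid). The phloroglucinol ring of the ynone carries three identical methoxymethyl (MOM) ethers, so its metalation and the later pyran closure cannot give regioisomers. TIPS = triisopropylsilyl.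

Step 1
Reactants: 1 phloroglucinol
Product: 2 1,3,5-tris(methoxymethoxy)benzene
Conditions: NaH, MOMCl, DMF, 0 °C to rt
Reagents that add atoms: chloromethyl methyl ether (MOMCl), COCCl
Why: Williamson O-alkylation of the sodium phenoxides with the hard, very reactive α-chloro ether gives the tris-acetal, which keeps the arene symmetrical and places two directing groups beside every ring position.

Step 2
Reactants: 2 1,3,5-tris(methoxymethoxy)benzene; 3 methyl (R)-glycidate
Product: 6 methyl (2R)-2-hydroxy-3-[2,4,6-tris(methoxymethoxy)phenyl]propanoate, via aryllithium 4 (not isolated), via arylmagnesium bromide 5 (not isolated)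
Conditions: n-BuLi, THF, 0 °C; MgBr2·OEt2, −30 °C; CuI (10 mol %), then 3, −30 to 0 °C; aqueous work-up
Reagents that add atoms: none
Why: Directed ortho-lithiation between two MOM ethers can give only one aryllithium because the arene is threefold symmetric, and after transmetalation the CuI-catalysed aryl transfer opens the epoxide by SN2 attack at its CH2 terminus (organocuprate epoxide opening), so the glycidate stereocentre is untouched and stays R.

Step 3
Reactants: 6 methyl (2R)-2-hydroxy-3-[2,4,6-tris(methoxymethoxy)phenyl]propanoate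
Product: 7 methyl (2R)-2-(benzyloxy)-3-[2,4,6-tris(methoxymethoxy)phenyl]propanoate
Conditions: BnBr, Ag2O, CH2Cl2, rt, dark
Reagents that add atoms: benzyl bromide, BrCc1ccccc1
Why: Silver-oxide-promoted Williamson benzylation etherifies the secondary alcohol without forming a free alkoxide, so the α-stereocentre of the ester is not exposed to epimerisation.

Step 4
Reactants: 7 methyl (2R)-2-(benzyloxy)-3-[2,4,6-tris(methoxymethoxy)phenyl]propanoate
Product: 9 (3R)-3-(benzyloxy)-5,7-dihydroxy-3,4-dihydro-2H-chromen-2-one, via triphenol ester 8 (not isolated)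
Conditions: HCl (1 M), MeOH, 40 °C; evaporate; TsOH (cat.), PhMe, 80 °C
Reagents that add atoms: none
Why: Acid-catalysed acetal exchange with methanol removes the three aryl MOM groups (the formaldehyde unit leaves as dimethoxymethane) and one of the two equivalent ortho phenols then lactonises onto the ester in a six-membered transesterification, which differentiates the ortho oxygens without any selectivity question and leaves C3 untouched.

Step 5
Reactants: 9 (3R)-3-(benzyloxy)-5,7-dihydroxy-3,4-dihydro-2H-chromen-2-one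
Product: 10 (3R)-3,5,7-tris(benzyloxy)-3,4-dihydro-2H-chromen-2-one
Conditions: BnBr, K2CO3, acetone, rt to 40 °C
Reagents that add atoms: benzyl bromide, BrCc1ccccc1
Why: Williamson etherification of the two phenols under carbonate conditions that are too weakly basic to enolise or open the lactone.

Step 6
Reactants: 11 2,3-dimethoxybenzoic acid
Product: 13 6,7-dimethoxy-2-benzofuran-1(3H)-one (meconin), via hydroxymethyl acid 12 (not isolated)
Conditions: 37 % aq. HCHO, conc. HCl, AcOH, 80 °C
Reagents that add atoms: formaldehyde, C=O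
Why: Blanc-type hydroxymethylation goes to the position para to the unhindered 3-methoxy group and ortho to the carboxyl, and the benzylic alcohol closes at once onto the acid to the five-membered lactone.

Step 7
Reactants: 13 6,7-dimethoxy-2-benzofuran-1(3H)-one
Product: 14 6,7-dihydroxy-2-benzofuran-1(3H)-one
Conditions: BBr3, CH2Cl2, −78 °C to rt; H2O
Reagents that add atoms: none
Why: BBr3 cleaves both aryl methyl ethers by bromide attack on the boron-complexed methyl groups, while the phthalide ring, if opened at all, recloses on aqueous work-up.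

Step 8
Reactants: 14 6,7-dihydroxy-2-benzofuran-1(3H)-one
Product: 15 4-bromo-6,7-dihydroxy-2-benzofuran-1(3H)-one
Conditions: Br2 (1.05 equiv), AcOH, rt
Reagents that add atoms: bromine, BrBr
Why: Electrophilic aromatic bromination takes the only position that is para to a hydroxyl (the chelated 7-OH) and meta to the lactone carbonyl, the alternative C5 being para to the carbonyl and only ortho to a hydroxyl.

Step 9
Reactants: 15 4-bromo-6,7-dihydroxy-2-benzofuran-1(3H)-one
Product: 16 4-bromo-6,7-(diphenylmethylenedioxy)-2-benzofuran-1(3H)-one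
Conditions: Ph2CCl2, Ph2O, 170 °C
Reagents that add atoms: dichlorodiphenylmethane, ClC(Cl)(c1ccccc1)c1ccccc1
Why: Thermal double O-alkylation of the catechol by the geminal dichloride gives the cyclic diphenylmethylene acetal, which is stable to base and organolithiums and is removed at the end by hydrogenolysis.

Step 10
Reactants: 16 4-bromo-6,7-(diphenylmethylenedioxy)-2-benzofuran-1(3H)-one
Product: 19 6-bromo-2,2-diphenyl-5-{[(triisopropylsilyl)oxy]methyl}-1,3-benzodioxole-4-carboxylic acid, via potassium hydroxy carboxylate 17 (not isolated), via bis-silyl compound 18 (not isolated)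
Conditions: KOH, THF/MeOH/H2O, rt; evaporate; TIPSCl, imidazole, DMF, 40 °C; K2CO3, MeOH/THF/H2O, rt; aq. KHSO4 to pH 4
Reagents that add atoms: potassium hydroxide, [K+].[OH-]; triisopropylsilyl chloride, CC(C)[Si](Cl)(C(C)C)C(C)C
Why: Saponification gives the potassium hydroxy carboxylate, which is silylated on both oxygens before acid could relactonise it, and carbonate methanolysis then cleaves only the labile silyl ester to leave the hindered primary silyl ether and the free acid.

Step 11
Reactants: 19 6-bromo-2,2-diphenyl-5-{[(triisopropylsilyl)oxy]methyl}-1,3-benzodioxole-4-carboxylic acid; 10 (3R)-3,5,7-tris(benzyloxy)-3,4-dihydro-2H-chromen-2-one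
Product: 21 2,2-diphenyl-6-[(3R)-3,5,7-tris(benzyloxy)-2-hydroxy-3,4-dihydro-2H-chromen-2-yl]-5-{[(triisopropylsilyl)oxy]methyl}-1,3-benzodioxole-4-carboxylic acid (hemiketal, both C2 epimers), via dilithio species 20 (not isolated)
Conditions: n-BuLi (1.0 equiv), THF, −78 °C; t-BuLi (2.0 equiv), −78 °C; then 10, −78 °C; aqueous work-up at pH 4–5
Reagents that add atoms: none
Why: After deprotonation of the acid, bromine–lithium exchange with two equivalents of t-BuLi gives the aryllithium (the lithium carboxylate is inert at −78 °C), which adds once to the activated aryl-ester carbonyl of the lactone, the lithium-chelated hemiketal alkoxide surviving until quench; the hemiketal carbon forms as a mixture, which is irrelevant because it becomes planar in step 12.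

Step 12
Reactants: 21 hemiketal acid
Product: 22 2,2-diphenyl-6-[(2R,3R)-3,5,7-tris(benzyloxy)-3,4-dihydro-2H-chromen-2-yl]-5-{[(triisopropylsilyl)oxy]methyl}-1,3-benzodioxole-4-carboxylic acid
Conditions: Et3SiH, BF3·OEt2, CH2Cl2, −78 to −50 °C
Reagents that add atoms: none
Why: BF3·OEt2 ionises the tertiary benzylic hemiketal to the cyclic oxocarbenium ion and Et3SiH delivers hydride (ionic hydrogenation of a lactol) to the face anti to the C3 benzyloxy group, which lies pseudoaxial to avoid allylic strain with the coplanar aryl group, so the 2,3-cis (2R,3R) flavan should result.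

Step 13
Reactants: 22 flavan acid
Product: 24 2-diazo-1-{2,2-diphenyl-6-[(2R,3R)-3,5,7-tris(benzyloxy)-3,4-dihydro-2H-chromen-2-yl]-5-{[(triisopropylsilyl)oxy]methyl}-1,3-benzodioxol-4-yl}ethan-1-one, via acid chloride 23 (not isolated)
Conditions: 1-chloro-N,N,2-trimethylprop-1-en-1-amine, CH2Cl2, 0 °C to rt; then CH2N2 (excess), Et2O, 0 °C
Reagents that add atoms: diazomethane, C=[N+]=[N-]
Why: The α-chloroenamine converts the hindered acid into its chloride under neutral conditions (bulky 2-(silyloxymethyl)benzoyl chlorides can be handled without lactonising), and diazomethane is C-acylated as in the first stage of an Arndt–Eistert sequence, a second equivalent removing HCl as chloromethane.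

Step 14
Reactants: 24 silyl-protected diazoketone
Product: 25 2-diazo-1-{5-(hydroxymethyl)-2,2-diphenyl-6-[(2R,3R)-3,5,7-tris(benzyloxy)-3,4-dihydro-2H-chromen-2-yl]-1,3-benzodioxol-4-yl}ethan-1-one
Conditions: TBAF, AcOH (1:1), THF, 0 °C to rt
Reagents that add atoms: none
Why: Buffered fluoride cleaves the primary silyl ether while the diazoketone, stable to fluoride and to weak acid, is untouched; the product may rest as its five-membered hemiketal, which reopens on oxidation.

Step 15
Reactants: 25 hydroxymethyl diazoketone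
Product: 26 4-(diazoacetyl)-2,2-diphenyl-6-[(2R,3R)-3,5,7-tris(benzyloxy)-3,4-dihydro-2H-chromen-2-yl]-1,3-benzodioxole-5-carbaldehyde
Conditions: MnO2 (activated, excess), CH2Cl2, rt
Reagents that add atoms: none
Why: Activated MnO2 oxidises the benzylic alcohol on its surface under neutral conditions that diazo compounds tolerate and cannot over-oxidise, and making the aldehyde last avoids the cyclic pseudo-acid chemistry of ortho-formyl benzoic acids.

Step 16
Reactants: 6 methyl (2R)-2-hydroxy-3-[2,4,6-tris(methoxymethoxy)phenyl]propanoate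
Product: 27 (2R)-2-hydroxy-N-methoxy-N-methyl-3-[2,4,6-tris(methoxymethoxy)phenyl]propanamide
Conditions: MeNHOMe·HCl, iPrMgCl, THF, −20 to 0 °C
Reagents that add atoms: N,O-dimethylhydroxylamine hydrochloride, CNOC.Cl
Why: The chloromagnesium amide of N,O-dimethylhydroxylamine aminolyses the methyl ester (Weinreb amide formation) while the hydroxyl is held as its magnesium alkoxide, which also protects the α-stereocentre from enolisation.

Step 17
Reactants: 27 hydroxy Weinreb amide; 28 3,4,5-tris(benzyloxy)benzoic acid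
Product: 29 (2R)-1-[methoxy(methyl)amino]-1-oxo-3-[2,4,6-tris(methoxymethoxy)phenyl]propan-2-yl 3,4,5-tris(benzyloxy)benzoate
Conditions: EDC·HCl, DMAP, CH2Cl2, 0 °C to rt
Reagents that add atoms: none
Why: Steglich esterification (carbodiimide activation, DMAP acyl transfer) acylates the secondary alcohol under mild conditions that do not epimerise the amide α-carbon.

Step 18
Reactants: 29 gallate Weinreb amide
Product: 31 (2R)-3-oxo-1-[2,4,6-tris(methoxymethoxy)phenyl]pent-4-yn-2-yl 3,4,5-tris(benzyloxy)benzoate, via magnesium hemiaminal 30 (not isolated)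
Conditions: HC≡CMgBr (2 equiv), THF, −40 to 0 °C; inverse quench into cold 0.5 M HCl
Reagents that add atoms: ethynylmagnesium bromide, C#C[Mg]Br
Why: Weinreb ketone synthesis: the acetylide adds to the chelation-activated N-methoxy amide faster than to the electron-rich benzoate ester, the five-membered magnesium chelate holds the tetrahedral intermediate until the inverse acidic quench, and the base-sensitive α-acyloxy ynone is therefore released only in acid and without free amine, with C2 unchanged.

Step 19
Reactants: 26 formyl diazoketone; 31 gallate ynone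
Product: 33 oxygen-bridged cycloadduct (benzo-fused 8-oxabicyclo[3.2.1]octadienone: ketone T1, bridgeheads T2 and T5 joined by oxygen, alkene T3=T4 with the (2R)-gallate-bearing acyl chain on T4; bridgeheads unassigned), via benzopyrylium olate 32 (not isolated)
Conditions: Rh2(OAc)4 (2 mol %), CH2Cl2, rt, slow addition of 26 to 31 (1.5 equiv)
Reagents that add atoms: none
Why: Rh2(OAc)4 (divalent rhodium) expels N2 from 26, and the electrophilic carbenoid is captured by a lone pair of the neighbouring formyl oxygen (six-membered ring closure by attack of O on the carbenoid carbon) to give the aromatic 2-benzopyrylium-4-olate 32. This carbonyl ylide adds suprafacially as a 1,3-dipole across the ynone triple bond in a concerted cycloaddition, forming T2–T3 and T5–T4 and with them the seven-membered carbocycle and its oxygen bridge. The closest known reaction type is the tandem carbenoid cyclisation–cycloaddition of ortho-carbonyl α-diazoacetophenones with alkynes, whose adducts are opened by acid to benzotropolones. The two new stereocentres are the bridgeheads T2 and T5: their mutual cis relation is fixed by the one-atom oxygen bridge, while their sense relative to the distant flavan and gallate centres is not controlled and need not be, since both become sp2 in step 20. The selectivity that matters is regiochemistry: the nucleophilic ylide carbon T2 (alpha to the ketone) must bond to the terminal beta carbon of the ynone, which conjugation with the ketone makes the electrophilic alkyne terminus. Capture of the carbenoid by the aldehyde is secured by the acetal-locked catechol oxygen, which has no migrating group and could only close a strained ring-fused oxonium ylide, and slow addition to excess ynone keeps 26 from acting as a second dipolarophile or carbene partner.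

Step 20
Reactants: 33 oxygen-bridged cycloadduct
Product: 36 methyl ketal of the gallated 2-(benzotropolonyl)chroman (2-methoxy, both C2 epimers; 5,7-dihydroxy; (3R)-gallate), via benzotropolone ketone 34 (not isolated), via triphenol ketone 35 (not isolated)
Conditions: HCl (0.5 M), MeOH/CH2Cl2, rt to 40 °C
Reagents that add atoms: methanol, CO
Why: Acid ionises the benzylic C–O bond of the oxygen bridge at T5 (cation stabilised by the para dioxole oxygen and the T3=T4 alkene), loss of the T2 proton gives the aromatic benzotropolone with the oxygen kept on T2, and methanolic acetal exchange removes the three MOM groups so that either of the two equivalent ortho phenols closes onto the ketone as the six-membered methyl ketal; C3 is not involved.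

Step 21
Reactants: 36 methyl ketal
Product: 37 hexa-O-benzyl diphenylmethylene-protected theaflavin gallate (gallated flavan 2R,3R cis with free 5,7-hydroxyls; free tropolone hydroxyl)
Conditions: Et3SiH, TMSOTf, CH2Cl2/MeCN, −40 to −20 °C; aq. NaHCO3
Reagents that add atoms: none
Why: TMSOTf ionises the ketal to the cyclic oxocarbenium ion and Et3SiH adds hydride anti to the C3 gallate (which can also shield its own face through acyloxonium participation), a reductive etherification of the kind used for gallated cis-flavans, so the new C2 centre should be R and cis to the ester.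

Step 22
Reactants: 37 protected theaflavin gallate
Product: 38 CNP0488827.1
Conditions: H2 (1 atm), Pd(OH)2/C, THF/MeOH, rt
Reagents that add atoms: none
Why: Hydrogenolysis over Pd(OH)2/C cleaves the six benzyl ethers and the diphenylmethylene acetal, these benzylic C–O bonds being far more reactive than the tropolone ring or the flavan C2–O bonds at one atmosphere and room temperature.

**Compound list**

1 | phloroglucinol | Oc1cc(O)cc(O)c1 | starting material
2 | 1,3,5-tris(methoxymethoxy)benzene | COCOc1cc(OCOC)cc(OCOC)c1 | intermediate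
3 | methyl (R)-glycidate | COC(=O)[C@H]1CO1 | starting material
4 | [2,4,6-tris(methoxymethoxy)phenyl]lithium | [Li]c1c(OCOC)cc(OCOC)cc1OCOC | intermediate (not isolated)
5 | [2,4,6-tris(methoxymethoxy)phenyl]magnesium bromide | Br[Mg]c1c(OCOC)cc(OCOC)cc1OCOC | intermediate (not isolated)
6 | methyl (2R)-2-hydroxy-3-[2,4,6-tris(methoxymethoxy)phenyl]propanoate | COC(=O)[C@H](O)Cc1c(OCOC)cc(OCOC)cc1OCOC | intermediate
7 | methyl (2R)-2-(benzyloxy)-3-[2,4,6-tris(methoxymethoxy)phenyl]propanoate | COC(=O)[C@H](OCc1ccccc1)Cc1c(OCOC)cc(OCOC)cc1OCOC | intermediate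
8 | methyl (2R)-2-(benzyloxy)-3-(2,4,6-trihydroxyphenyl)propanoate | COC(=O)[C@H](OCc1ccccc1)Cc1c(O)cc(O)cc1O | intermediate (not isolated)
9 | (3R)-3-(benzyloxy)-5,7-dihydroxy-3,4-dihydro-2H-chromen-2-one | O=C1Oc2cc(O)cc(O)c2C[C@H]1OCc1ccccc1 | intermediate
10 | (3R)-3,5,7-tris(benzyloxy)-3,4-dihydro-2H-chromen-2-one | O=C1Oc2cc(OCc3ccccc3)cc(OCc3ccccc3)c2C[C@H]1OCc1ccccc1 | intermediate
11 | 2,3-dimethoxybenzoic acid | COc1cccc(C(=O)O)c1OC | starting material
12 | 6-(hydroxymethyl)-2,3-dimethoxybenzoic acid | COc1ccc(CO)c(C(=O)O)c1OC | intermediate (not isolated)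
13 | 6,7-dimethoxy-2-benzofuran-1(3H)-one (meconin) | COc1ccc2c(c1OC)C(=O)OC2 | intermediate
14 | 6,7-dihydroxy-2-benzofuran-1(3H)-one | Oc1ccc2c(c1O)C(=O)OC2 | intermediate
15 | 4-bromo-6,7-dihydroxy-2-benzofuran-1(3H)-one | Oc1cc(Br)c2c(c1O)C(=O)OC2 | intermediate
16 | 4-bromo-6,7-(diphenylmethylenedioxy)-2-benzofuran-1(3H)-one | O=C1OCc2c(Br)cc3OC(c4ccccc4)(c4ccccc4)Oc3c12 | intermediate
17 | potassium 6-bromo-5-(hydroxymethyl)-2,2-diphenyl-1,3-benzodioxole-4-carboxylate | [K+].[O-]C(=O)c1c(CO)c(Br)cc2OC(c3ccccc3)(c3ccccc3)Oc12 | intermediate (not isolated)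
18 | triisopropylsilyl 6-bromo-2,2-diphenyl-5-{[(triisopropylsilyl)oxy]methyl}-1,3-benzodioxole-4-carboxylate | CC(C)[Si](OC(=O)c1c(CO[Si](C(C)C)(C(C)C)C(C)C)c(Br)cc2OC(c3ccccc3)(c3ccccc3)Oc12)(C(C)C)C(C)C | intermediate (not isolated)
19 | 6-bromo-2,2-diphenyl-5-{[(triisopropylsilyl)oxy]methyl}-1,3-benzodioxole-4-carboxylic acid | OC(=O)c1c(CO[Si](C(C)C)(C(C)C)C(C)C)c(Br)cc2OC(c3ccccc3)(c3ccccc3)Oc12 | intermediate
20 | lithium 6-lithio-2,2-diphenyl-5-{[(triisopropylsilyl)oxy]methyl}-1,3-benzodioxole-4-carboxylate | [Li]OC(=O)c1c(CO[Si](C(C)C)(C(C)C)C(C)C)c([Li])cc2OC(c3ccccc3)(c3ccccc3)Oc12 | intermediate (not isolated)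
21 | 2,2-diphenyl-6-[(3R)-3,5,7-tris(benzyloxy)-2-hydroxy-3,4-dihydro-2H-chromen-2-yl]-5-{[(triisopropylsilyl)oxy]methyl}-1,3-benzodioxole-4-carboxylic acid | OC(=O)c1c(CO[Si](C(C)C)(C(C)C)C(C)C)c(C3(O)Oc4cc(OCc5ccccc5)cc(OCc5ccccc5)c4C[C@H]3OCc3ccccc3)cc2OC(c3ccccc3)(c3ccccc3)Oc12 | intermediate
22 | 2,2-diphenyl-6-[(2R,3R)-3,5,7-tris(benzyloxy)-3,4-dihydro-2H-chromen-2-yl]-5-{[(triisopropylsilyl)oxy]methyl}-1,3-benzodioxole-4-carboxylic acid | OC(=O)c1c(CO[Si](C(C)C)(C(C)C)C(C)C)c([C@H]3Oc4cc(OCc5ccccc5)cc(OCc5ccccc5)c4C[C@H]3OCc3ccccc3)cc2OC(c3ccccc3)(c3ccccc3)Oc12 | intermediate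
23 | carbonyl chloride of 22 | ClC(=O)c1c(CO[Si](C(C)C)(C(C)C)C(C)C)c([C@H]3Oc4cc(OCc5ccccc5)cc(OCc5ccccc5)c4C[C@H]3OCc3ccccc3)cc2OC(c3ccccc3)(c3ccccc3)Oc12 | intermediate (not isolated)
24 | 2-diazo-1-{2,2-diphenyl-6-[(2R,3R)-3,5,7-tris(benzyloxy)-3,4-dihydro-2H-chromen-2-yl]-5-{[(triisopropylsilyl)oxy]methyl}-1,3-benzodioxol-4-yl}ethan-1-one | [N-]=[N+]=CC(=O)c1c(CO[Si](C(C)C)(C(C)C)C(C)C)c([C@H]3Oc4cc(OCc5ccccc5)cc(OCc5ccccc5)c4C[C@H]3OCc3ccccc3)cc2OC(c3ccccc3)(c3ccccc3)Oc12 | intermediate
25 | 2-diazo-1-{5-(hydroxymethyl)-2,2-diphenyl-6-[(2R,3R)-3,5,7-tris(benzyloxy)-3,4-dihydro-2H-chromen-2-yl]-1,3-benzodioxol-4-yl}ethan-1-one | [N-]=[N+]=CC(=O)c1c(CO)c([C@H]3Oc4cc(OCc5ccccc5)cc(OCc5ccccc5)c4C[C@H]3OCc3ccccc3)cc2OC(c3ccccc3)(c3ccccc3)Oc12 | intermediate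
26 | 4-(diazoacetyl)-2,2-diphenyl-6-[(2R,3R)-3,5,7-tris(benzyloxy)-3,4-dihydro-2H-chromen-2-yl]-1,3-benzodioxole-5-carbaldehyde (formyl diazoketone, key-step precursor) | [N-]=[N+]=CC(=O)c1c(C=O)c([C@H]3Oc4cc(OCc5ccccc5)cc(OCc5ccccc5)c4C[C@H]3OCc3ccccc3)cc2OC(c3ccccc3)(c3ccccc3)Oc12 | intermediate
27 | (2R)-2-hydroxy-N-methoxy-N-methyl-3-[2,4,6-tris(methoxymethoxy)phenyl]propanamide | CON(C)C(=O)[C@H](O)Cc1c(OCOC)cc(OCOC)cc1OCOC | intermediate
28 | 3,4,5-tris(benzyloxy)benzoic acid | OC(=O)c1cc(OCc2ccccc2)c(OCc2ccccc2)c(OCc2ccccc2)c1 | starting material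
29 | (2R)-1-[methoxy(methyl)amino]-1-oxo-3-[2,4,6-tris(methoxymethoxy)phenyl]propan-2-yl 3,4,5-tris(benzyloxy)benzoate | CON(C)C(=O)[C@H](OC(=O)c1cc(OCc2ccccc2)c(OCc2ccccc2)c(OCc2ccccc2)c1)Cc1c(OCOC)cc(OCOC)cc1OCOC | intermediate
30 | bromomagnesium hemiaminal alkoxide from acetylide addition to 29 | CON(C)C(O[Mg]Br)(C#C)[C@H](OC(=O)c1cc(OCc2ccccc2)c(OCc2ccccc2)c(OCc2ccccc2)c1)Cc1c(OCOC)cc(OCOC)cc1OCOC | intermediate (not isolated)
31 | (2R)-3-oxo-1-[2,4,6-tris(methoxymethoxy)phenyl]pent-4-yn-2-yl 3,4,5-tris(benzyloxy)benzoate (gallate ynone, key-step precursor) | O=C(O[C@@H](C(=O)C#C)Cc1c(OCOC)cc(OCOC)cc1OCOC)c1cc(OCc2ccccc2)c(OCc2ccccc2)c(OCc2ccccc2)c1 | intermediate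
32 | dioxole-fused 2-benzopyrylium-4-olate (carbonyl ylide from 26) carrying the (2R,3R)-tribenzyloxyflavan | [O-]c1c[o+]cc2c([C@H]3Oc4cc(OCc5ccccc5)cc(OCc5ccccc5)c4C[C@H]3OCc3ccccc3)cc3OC(c4ccccc4)(c4ccccc4)Oc3c12 | intermediate (not isolated)
33 | oxygen-bridged cycloadduct: benzo-fused 8-oxabicyclo[3.2.1]octadienone with the (2R)-gallate acyl chain on T4, bridgeheads unassigned | O=C(O[C@@H](C(=O)C1=CC2OC1c1c([C@H]3Oc4cc(OCc5ccccc5)cc(OCc5ccccc5)c4C[C@H]3OCc3ccccc3)cc3OC(c4ccccc4)(c4ccccc4)Oc3c1C2=O)Cc1c(OCOC)cc(OCOC)cc1OCOC)c1cc(OCc2ccccc2)c(OCc2ccccc2)c(OCc2ccccc2)c1 | intermediate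
34 | benzotropolone ketone with the tris-MOM aryl chain and (2R)-gallate | O=C(O[C@@H](C(=O)c1cc(=O)c(O)c2c3OC(c4ccccc4)(c4ccccc4)Oc3cc([C@H]3Oc4cc(OCc5ccccc5)cc(OCc5ccccc5)c4C[C@H]3OCc3ccccc3)c2c1)Cc1c(OCOC)cc(OCOC)cc1OCOC)c1cc(OCc2ccccc2)c(OCc2ccccc2)c(OCc2ccccc2)c1 | intermediate (not isolated)
35 | benzotropolone ketone with the 2,4,6-trihydroxyphenyl chain and (2R)-gallate | O=C(O[C@@H](C(=O)c1cc(=O)c(O)c2c3OC(c4ccccc4)(c4ccccc4)Oc3cc([C@H]3Oc4cc(OCc5ccccc5)cc(OCc5ccccc5)c4C[C@H]3OCc3ccccc3)c2c1)Cc1c(O)cc(O)cc1O)c1cc(OCc2ccccc2)c(OCc2ccccc2)c(OCc2ccccc2)c1 | intermediate (not isolated)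
36 | methyl ketal: (3R)-5,7-dihydroxy-2-methoxy-2-(benzotropolonyl)chroman-3-yl tri-O-benzylgallate | O=C(O[C@@H]1Cc2c(O)cc(O)cc2OC1(OC)c1cc(=O)c(O)c2c3OC(c4ccccc4)(c4ccccc4)Oc3cc([C@H]3Oc4cc(OCc5ccccc5)cc(OCc5ccccc5)c4C[C@H]3OCc3ccccc3)c2c1)c1cc(OCc2ccccc2)c(OCc2ccccc2)c(OCc2ccccc2)c1 | intermediate
37 | protected theaflavin gallate: (2R,3R)-cis gallated flavan closed, six benzyl ethers and the diphenylmethylene acetal in place | O=C(O[C@@H]1Cc2c(O)cc(O)cc2O[C@@H]1c1cc(=O)c(O)c2c3OC(c4ccccc4)(c4ccccc4)Oc3cc([C@H]3Oc4cc(OCc5ccccc5)cc(OCc5ccccc5)c4C[C@H]3OCc3ccccc3)c2c1)c1cc(OCc2ccccc2)c(OCc2ccccc2)c(OCc2ccccc2)c1 | intermediate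
38 | CNP0488827.1 | O=C(O[C@@H]1Cc2c(O)cc(O)cc2O[C@@H]1c1cc(=O)c(O)c2c(O)c(O)cc([C@H]3Oc4cc(O)cc(O)c4C[C@H]3O)c2c1)c1cc(O)c(O)c(O)c1 | target

**Totals.** 22 steps in all. The longest linear sequence is 14 steps (steps 6–15, then 19–22; the line through steps 1–5, 11–15 and 19–22 is equally long).

**Steps most likely to fail**

Step 19. The carbenoid may be consumed before it closes onto the formyl oxygen (addition to the ynone π bond, coupling with a second diazoketone), or the ylide may add to the aldehyde of unreacted 26 or dimerise faster than it meets the ynone. The fallback generates the same benzopyrylium olate without a free metal carbenoid in the presence of the ynone. It sets out from 26: Rh2(OAc)4-catalysed O–H insertion into water in wet THF should give the hydroxymethyl ketone, which closes onto the neighbouring aldehyde as the 1-hydroxyisochroman-4-one F1. Acetylation (Ac2O, pyridine) should give the 1-acetoxyisochroman-4-one F2. Warming F2 with 31 and a hindered amine (iPr2NEt, MeCN, 40–60 °C) eliminates acetic acid to the olate 32, which is trapped in situ by 31, and the route is rejoined at 33.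

Step 11. The lithium hemiketal alkoxide may lose phenoxide and the ketone so formed may take up a second aryllithium; the hindered aryllithium may instead deprotonate the lactone at C3, eroding the stereocentre. The fallback replaces the lactone by an open-chain N-methoxy-N-methyl amide, whose chelated adduct allows one addition only and whose α-hydrogen is less acidic. It sets out from 10: aminolysis with AlMe3/MeNHOMe·HCl should open the lactone to the phenol amide F3, and TBSCl/imidazole should give the aryl silyl ether F4. Addition of the dilithio species 20 at −78 °C should give the ketone F5. One equivalent of AcOH-buffered TBAF at −20 °C removes the aryl silyl ether in preference to the hindered alkyl TIPS ether, and the freed phenol closes onto the ketone to return to the route at 21.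

Step 18. The acetylide may attack the gallate carbonyl, or the gallate may shift to the magnesium hemiaminal oxygen, so that the ester is lost before the ketone is released; liberated amine may also add to the ynone during quench. The fallback introduces the alkyne before the gallate and keeps its terminus silylated during acylation. It sets out from 27: excess LiC≡CSiMe3 (THF, −78 to −20 °C, acidic quench) should give the hydroxy silyl-ynone F6, and esterification with 28 (EDC·HCl, DMAP, 0 °C) should give the gallate silyl-ynone F7, whose β-silyl group shields the alkyne from amine addition. AcOH-buffered TBAF at −40 °C then removes the silyl group and the route is rejoined at 31.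

**Further compounds**

F1 | step 19 | 1-hydroxyisochroman-4-one (lactol) bearing the diphenylmethylene acetal and the (2R,3R)-tribenzyloxyflavan | OC1OCC(=O)c2c3OC(c4ccccc4)(c4ccccc4)Oc3cc([C@H]3Oc4cc(OCc5ccccc5)cc(OCc5ccccc5)c4C[C@H]3OCc3ccccc3)c21
F2 | step 19 | 1-acetoxyisochroman-4-one derived from F1 | CC(=O)OC1OCC(=O)c2c3OC(c4ccccc4)(c4ccccc4)Oc3cc([C@H]3Oc4cc(OCc5ccccc5)cc(OCc5ccccc5)c4C[C@H]3OCc3ccccc3)c21
F3 | step 11 | (2R)-2-(benzyloxy)-3-[2,4-bis(benzyloxy)-6-hydroxyphenyl]-N-methoxy-N-methylpropanamide | CON(C)C(=O)[C@H](OCc1ccccc1)Cc1c(O)cc(OCc2ccccc2)cc1OCc1ccccc1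
F4 | step 11 | (2R)-2-(benzyloxy)-3-{2,4-bis(benzyloxy)-6-[(tert-butyldimethylsilyl)oxy]phenyl}-N-methoxy-N-methylpropanamide | CON(C)C(=O)[C@H](OCc1ccccc1)Cc1c(O[Si](C)(C)C(C)(C)C)cc(OCc2ccccc2)cc1OCc1ccccc1
F5 | step 11 | 6-[(2R)-2-(benzyloxy)-3-{2,4-bis(benzyloxy)-6-[(tert-butyldimethylsilyl)oxy]phenyl}propanoyl]-2,2-diphenyl-5-{[(triisopropylsilyl)oxy]methyl}-1,3-benzodioxole-4-carboxylic acid | OC(=O)c1c(CO[Si](C(C)C)(C(C)C)C(C)C)c(C(=O)[C@H](OCc3ccccc3)Cc3c(O[Si](C)(C)C(C)(C)C)cc(OCc4ccccc4)cc3OCc3ccccc3)cc2OC(c3ccccc3)(c3ccccc3)Oc12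
F6 | step 18 | (4R)-4-hydroxy-5-[2,4,6-tris(methoxymethoxy)phenyl]-1-(trimethylsilyl)pent-1-yn-3-one | C[Si](C)(C)C#CC(=O)[C@H](O)Cc1c(OCOC)cc(OCOC)cc1OCOC
F7 | step 18 | (2R)-3-oxo-1-[2,4,6-tris(methoxymethoxy)phenyl]-5-(trimethylsilyl)pent-4-yn-2-yl 3,4,5-tris(benzyloxy)benzoate | O=C(O[C@@H](C(=O)C#C[Si](C)(C)C)Cc1c(OCOC)cc(OCOC)cc1OCOC)c1cc(OCc2ccccc2)c(OCc2ccccc2)c(OCc2ccccc2)c1
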